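The ring-fusion bond C5–C10 is the disconnection on which everything rests. C5 and C10 face each other across the ten-carbon periphery C1–C10 that encloses rings A and B, so a cyclodecene is made first and stitched transannularly. In one operation, hydrogen atom transfer to the C10=C20 methylene gives a tertiary C10 radical that adds to C5 of the ring-trans C4=C5 enoate, closing rings A and B and setting C10, C5 and C4. The precursor 29 is a ten-membered (Z)-enoate with the C10 methylene, the complete side chain on C9 and an equatorial silyl ether on C8; C8 and C9 come from one syn-aldol, C1 from a sulfone linchpin.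

Key step: step 19

Remark on numbering: labdane numbering is used for every intermediate (ring periphery C1–C10, side chain C11–C16, C17 on C8, C18 and C19 on C4, C20 on C10).

Remark on design: C8 is carried as a secondary silyl ether and oxidised only after the ring fusion exists. This avoids a C8 ketone or ketal next to a C9 stereocentre that is also allylic to C10=C20, and it keeps an axial oxygen and O–CH2 hydrogens away from the C10 radical. It also lets one aldol set C8 and C9 so that both substituents are equatorial in the chair–chair fold.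

Step 1
Reactants: 1 (R)-mevalonolactone
Product: 2 (3R)-3,5-dihydroxy-3-methyl-1-(pyrrolidin-1-yl)pentan-1-one
Conditions: pyrrolidine, THF, 50 °C
Reagents that add atoms: pyrrolidine C1CCNC1
Why: Aminolysis of the δ-lactone opens the ring at the acyl carbon, so the two CH2CH2O arms of the carbinol become different (C15 amide, C11 alcohol) before any reduction could make them equivalent; the stereocentre is untouched.

Step 2
Reactants: 2 (3R)-3,5-dihydroxy-3-methyl-1-(pyrrolidin-1-yl)pentan-1-one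
Product: 3 (3R)-3-methyl-1-(pyrrolidin-1-yl)-3,5-bis(triethylsilyloxy)pentan-1-one
Conditions: Et3SiOTf, 2,6-lutidine, CH2Cl2, −78 to 0 °C
Reagents that add atoms: triethylsilyl triflate CC[Si](CC)(CC)OS(=O)(=O)C(F)(F)F
Why: Silyl triflate silylation should protect the primary and the hindered tertiary alcohol in one operation.

Step 3
Reactants: 3 (3R)-3-methyl-1-(pyrrolidin-1-yl)-3,5-bis(triethylsilyloxy)pentan-1-one
Product: 4 (3S)-3-methyl-3,5-bis(triethylsilyloxy)pentan-1-ol
Conditions: LiH2NBH3 (from BH3·NH3 and LiN(iPr)2), THF, 0 to 23 °C; aq. NH4Cl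
Reagents that add atoms: none
Why: Amide reduction with lithium amidotrihydroborate cleaves the C–N bond of a tertiary amide to the primary alcohol (C15) without touching silyl ethers.

Step 4
Reactants: 4 (3S)-3-methyl-3,5-bis(triethylsilyloxy)pentan-1-ol
Product: 5 (3R)-1-(tert-butyldimethylsilyloxy)-3-methyl-3,5-bis(triethylsilyloxy)pentane
Conditions: t-BuMe2SiCl, imidazole, DMF, 23 °C
Reagents that add atoms: tert-butyldimethylsilyl chloride CC(C)(C)[Si](C)(C)Cl
Why: Standard silylation of the only free alcohol puts the robust silyl ether on C15.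

Step 5
Reactants: 5 (3R)-1-(tert-butyldimethylsilyloxy)-3-methyl-3,5-bis(triethylsilyloxy)pentane
Product: 6 (3S)-5-(tert-butyldimethylsilyloxy)-3-methyl-3-(triethylsilyloxy)pentanal
Conditions: (COCl)2, DMSO, CH2Cl2, −78 to −30 °C; Et3N, −78 to 0 °C
Reagents that add atoms: none
Why: Swern oxidation converts a primary triethylsilyl ether directly into the aldehyde (C11), while the primary TBS ether and the tertiary TES ether are inert to the chlorosulfonium reagent.

Step 6
Reactants: 6 (3S)-5-(tert-butyldimethylsilyloxy)-3-methyl-3-(triethylsilyloxy)pentanal; 7 benzyl (triphenylphosphoranylidene)acetate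
Product: 8 benzyl (2E,5R)-7-(tert-butyldimethylsilyloxy)-5-methyl-5-(triethylsilyloxy)hept-2-enoate
Conditions: CH2Cl2, 23 °C
Reagents that add atoms: none
Why: Wittig olefination with a stabilised ylide is neutral, so the β-silyloxy aldehyde should not eliminate, and it adds C9 and C10.

Step 7
Reactants: 8 benzyl (2E,5R)-7-(tert-butyldimethylsilyloxy)-5-methyl-5-(triethylsilyloxy)hept-2-enoate
Product: 9 (5R)-7-(tert-butyldimethylsilyloxy)-5-methyl-5-(triethylsilyloxy)heptanoic acid
Conditions: H2 (1 atm), Pd/C, EtOAc, 23 °C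
Reagents that add atoms: none
Why: Heterogeneous hydrogenation saturates C9–C11 and hydrogenolyses the benzyl ester in the same operation; ethyl acetate as solvent keeps the TES ether intact.

Step 8
Reactants: 9 (5R)-7-(tert-butyldimethylsilyloxy)-5-methyl-5-(triethylsilyloxy)heptanoic acid; 10 (S)-4-benzyloxazolidin-2-one
Product: 12 (S)-4-benzyl-3-[(5R)-7-(tert-butyldimethylsilyloxy)-5-methyl-5-(triethylsilyloxy)heptanoyl]oxazolidin-2-one, via mixed pivalic anhydride 11 (not isolated)
Conditions: t-BuCOCl, Et3N, THF, −20 °C; then 10, LiCl, −20 to 23 °C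
Reagents that add atoms: none
Why: N-Acylation of the oxazolidinone through the mixed anhydride is mild enough for both silyl ethers.

Step 9
Reactants: 13 methyl 2-[bis(2,2,2-trifluoroethoxy)phosphoryl]acetate; 14 1-chloro-2-iodoethane
Product: 15 methyl 2-[bis(2,2,2-trifluoroethoxy)phosphoryl]-4-chlorobutanoate (racemic)
Conditions: NaH, DMF, 0 °C; then 14 (excess), 0 to 23 °C
Reagents that add atoms: none
Why: SN2 C-alkylation of the stabilised phosphonoacetate anion occurs at the iodide end; the much poorer chloride leaving group is kept as the later electrophile on C2, and below room temperature it should not close a cyclopropane.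

Step 10
Reactants: 15 methyl 2-[bis(2,2,2-trifluoroethoxy)phosphoryl]-4-chlorobutanoate; 16 pent-4-enal
Product: 17 methyl (2Z)-2-(2-chloroethyl)hepta-2,6-dienoate
Conditions: KN(SiMe3)2, 18-crown-6, THF, −78 °C; then 16
Reagents that add atoms: none
Why: Still–Gennari olefination: the trifluoroethyl phosphonate eliminates fast from the kinetic adduct and should give the (Z)-enoate, the C4=C5 geometry in which C3 and C6 are trans.

Step 11
Reactants: 17 methyl (2Z)-2-(2-chloroethyl)hepta-2,6-dienoate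
Product: 19 methyl (2Z)-2-(2-chloroethyl)-6-oxohex-2-enoate, via vicinal diol 18 (not isolated)
Conditions: OsO4 (cat.), NaIO4, 2,6-lutidine, dioxane/H2O, 23 °C
Reagents that add atoms: osmium tetroxide O=[Os](=O)(=O)=O; sodium periodate [Na+].[O-]I(=O)(=O)=O
Why: Johnson–Lemieux oxidation: OsO4 dihydroxylates the electron-rich monosubstituted alkene much faster than the trisubstituted enoate, and periodate cleaves the diol to the C8 aldehyde.

Step 12
Reactants: 12 (S)-4-benzyl-3-[(5R)-7-(tert-butyldimethylsilyloxy)-5-methyl-5-(triethylsilyloxy)heptanoyl]oxazolidin-2-one; 19 methyl (2Z)-2-(2-chloroethyl)-6-oxohex-2-enoate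
Product: 21 (S)-4-benzyl-3-[(2S,3R,6Z)-9-chloro-3-hydroxy-7-(methoxycarbonyl)-2-{(3R)-5-(tert-butyldimethylsilyloxy)-3-methyl-3-(triethylsilyloxy)pentyl}non-6-enoyl]oxazolidin-2-one, via dibutylboron enolate 20 (not isolated)
Conditions: Bu2BOTf, iPr2NEt, CH2Cl2, 0 °C; then 19, −78 to 0 °C; H2O2, pH 7 buffer, MeOH
Reagents that add atoms: none
Why: Evans syn-aldol: the (Z)-boron enolate reacts through a closed chair transition state on the face away from the benzyl group and sets C9 and C8 together as (2S,3R), which later places the C9 side chain and the C8 oxygen both equatorial.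

Step 13
Reactants: 21 syn-aldol adduct
Product: 22 methyl (2Z,6R,7S)-2-(2-chloroethyl)-6-hydroxy-8-[methoxy(methyl)amino]-8-oxo-7-[(3R)-5-(tert-butyldimethylsilyloxy)-3-methyl-3-(triethylsilyloxy)pentyl]oct-2-enoate
Conditions: MeNH(OMe)·HCl, AlMe3, CH2Cl2, −20 to 0 °C
Reagents that add atoms: N,O-dimethylhydroxylamine hydrochloride CNOC.Cl
Why: Aluminium amide transamination, assisted by the free β-hydroxyl, releases the auxiliary and gives the Weinreb amide without epimerising C9; the conjugated methyl ester is far less reactive at this temperature.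

Step 14
Reactants: 22 Weinreb amide
Product: 23 methyl (2Z,6R,7S)-6-(tert-butyldimethylsilyloxy)-2-(2-chloroethyl)-8-[methoxy(methyl)amino]-8-oxo-7-[(3R)-5-(tert-butyldimethylsilyloxy)-3-methyl-3-(triethylsilyloxy)pentyl]oct-2-enoate
Conditions: t-BuMe2SiOTf, 2,6-lutidine, CH2Cl2, −78 to 0 °C
Reagents that add atoms: tert-butyldimethylsilyl triflate CC(C)(C)[Si](C)(C)OS(=O)(=O)C(F)(F)F
Why: Silyl triflate silylation of the secondary alcohol blocks retro-aldol and β-elimination in the basic steps that follow.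

Step 15
Reactants: 23 silylated Weinreb amide; 24 methyl phenyl sulfone
Product: 25 methyl (2Z,6R,7S)-6-(tert-butyldimethylsilyloxy)-2-(2-chloroethyl)-8-oxo-9-(phenylsulfonyl)-7-[(3R)-5-(tert-butyldimethylsilyloxy)-3-methyl-3-(triethylsilyloxy)pentyl]non-2-enoate
Conditions: 24, n-BuLi, THF, −78 °C; then 23, −78 to −40 °C; aq. NH4Cl
Reagents that add atoms: none
Why: Acyl substitution of the Weinreb amide by (phenylsulfonyl)methyllithium stops at the ketone because the chelated adduct survives until quench; it installs C1 as a soft nucleophile next to C10, while the hindered conjugated ester and the alkyl chloride should react far more slowly at low temperature.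

Step 16
Reactants: 25 acyclic β-keto sulfone
Product: 27 methyl (1Z,5R,6S)-5-(tert-butyldimethylsilyloxy)-7-oxo-8-(phenylsulfonyl)-6-[(3R)-5-(tert-butyldimethylsilyloxy)-3-methyl-3-(triethylsilyloxy)pentyl]cyclodec-1-ene-1-carboxylate (epimers at the sulfone carbon C1), via iodide 26 (not isolated)
Conditions: Cs2CO3, NaI, MeCN, 70 °C, slow addition to 0.002 M
Reagents that add atoms: none
Why: Intramolecular C-alkylation of the stabilised β-keto sulfone carbanion (Finkelstein exchange in the flask, high dilution) forms C1–C2 and the ten-membered ring; the mild base leaves the enoate, C9 and the silyl ethers alone.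

Step 17
Reactants: 27 macrocyclic β-keto sulfone
Product: 28 methyl (1Z,5R,6S)-5-(tert-butyldimethylsilyloxy)-7-oxo-6-[(3R)-5-(tert-butyldimethylsilyloxy)-3-methyl-3-(triethylsilyloxy)pentyl]cyclodec-1-ene-1-carboxylate
Conditions: SmI2, THF/MeOH, −78 °C
Reagents that add atoms: none
Why: Reductive desulfonylation of a β-keto sulfone by SmI2 is fast at low temperature without HMPA, conditions under which the enoate should not be reduced; the samarium enolate is protonated at C1.

Step 18
Reactants: 28 macrocyclic C10 ketone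
Product: 29 methyl (1Z,5R,6R)-5-(tert-butyldimethylsilyloxy)-7-methylidene-6-[(3R)-5-(tert-butyldimethylsilyloxy)-3-methyl-3-(triethylsilyloxy)pentyl]cyclodec-1-ene-1-carboxylate (ring C1–C10 with C4=C5 (Z)-enoate, C10=C20 methylene, C8 OTBS, side chain on C9)
Conditions: Zn, CH2Br2, TiCl4, THF/CH2Cl2, 0 to 23 °C
Reagents that add atoms: dibromomethane BrCBr
Why: Takai–Lombardo methylenation is non-basic, so the C9 stereocentre α to the ketone and the β-silyloxy group should survive, and it discriminates the ketone from the ester.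

Step 19
Reactants: 29 ten-membered (Z)-enoate with C10 methylene
Product: 30 methyl (13R)-8α,15-bis(tert-butyldimethylsilyloxy)-13-(triethylsilyloxy)-17,18-dinorlabdan-19-oate (trans-decalin; 5α-H, 9α-H, 10β-methyl; C4–H as either epimer)
Conditions: Fe(acac)3 (30 mol %), PhSiH3, EtOH/ethylene glycol, 60 °C, 0.005 M
Reagents that add atoms: none
Why: Proposed new method: an iron hydride formed from Fe(acac)3 and PhSiH3 transfers a hydrogen atom to C20, the tertiary C10 radical adds across the ring to C5 (the β-carbon of the enoate), and the C4 radical is reduced to the ester enolate and protonated by the solvent. The closest known reaction type is the iron-mediated hydrogen atom transfer reductive olefin coupling in its intramolecular 6-exo form, together with transannular closures of cyclodecenes to decalins. The single new bond C5–C10 closes ring B in a 6-exo mode and ring A in a 6-endo mode with respect to the enoate, both through chair-like halves of the ten-membered ring. C5 is set trans to the C10 methyl because the ring-trans C4=C5 geometry holds C3 and C6 anti in the chair–chair fold; C10 is set by the C9 side chain and the C8 silyl ether, which both take equatorial sites and so fix the face of the radical that meets C5; C4 forms without control and is erased in step 20. The step needs the hydrogen atom to go to the electron-rich 1,1-disubstituted alkene and not to the enoate, and attack at C5 and not C4; both follow from the polarity match between the nucleophilic tertiary radical and the β-carbon of the acceptor. High dilution is used to suppress intermolecular coupling.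

Step 20
Reactants: 30 decalin C19 ester with C4–H
Product: 32 methyl (13R)-8α,15-bis(tert-butyldimethylsilyloxy)-13-(triethylsilyloxy)-17-norlabdan-19-oate (4α-methyl C18, axial ester C19), via lithium ester enolate 31 (not isolated)
Conditions: LiN(iPr)2, THF, −78 to 0 °C; then MeI, DMPU, −78 to 0 °C
Reagents that add atoms: iodomethane CI
Why: Ester enolate alkylation: the exocyclic C4 enolate should be methylated from the equatorial α face, away from the axial C10 methyl, which leaves the ester axial (C19) and sets C4.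

Step 21
Reactants: 32 C4-methylated tris-silyl ether
Product: 33 methyl (13R)-8α,13,15-trihydroxy-17-norlabdan-19-oate
Conditions: Bu4NF, THF, 50 °C
Reagents that add atoms: none
Why: Fluoride-mediated desilylation cleaves all three silyl ethers; the hindered axial methyl ester is not attacked.

Step 22
Reactants: 33 triol ester
Product: 35 (13R)-13-hydroxy-19-methoxy-8,19-dioxo-17-norlabdan-15-oic acid, via keto aldehyde 34 (not isolated)
Conditions: RuCl3 (cat.), NaIO4, MeCN/EtOAc/H2O, 23 °C
Reagents that add atoms: sodium periodate [Na+].[O-]I(=O)(=O)=O; water O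
Why: RuO4 generated in the flask oxidises the primary alcohol to the carboxylic acid (C15) and the secondary alcohol to the ketone (C8) in one operation and leaves the tertiary alcohol and the ester alone.

Step 23
Reactants: 35 C8 keto acid
Product: 36 (13R)-13-hydroxy-19-methoxy-19-oxolabd-8(17)-en-15-oic acid
Conditions: Ph3PCH3Br, KOtBu (excess), toluene, 0 to 80 °C; then cold aq. HCl to pH 3
Reagents that add atoms: methyltriphenylphosphonium bromide C[P+](c1ccccc1)(c1ccccc1)c1ccccc1.[Br-]
Why: Wittig methylenation with excess ylide tolerates the carboxylate and the alkoxide and converts the C8 ketone into the exocyclic methylene; any epimerisation at C9 returns the equatorial side chain.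

Step 24
Reactants: 36 C19 methyl ester
Product: 37 (4S,5R,9S,10R,13R)-13-hydroxylabd-8(17)-ene-15,19-dioic acid (target)
Conditions: n-PrSH, n-BuLi, HMPA, 23 °C; then cold aq. HCl to pH 3
Reagents that add atoms: none
Why: The neopentyl axial ester resists saponification, so it is cleaved by SN2 demethylation at the O-methyl carbon with a thiolate, which leaves the alkene and the tertiary alcohol untouched.

Compound list

1 | (R)-mevalonolactone | C[C@@]1(O)CCOC(=O)C1 | starting material
2 | (3R)-3,5-dihydroxy-3-methyl-1-(pyrrolidin-1-yl)pentan-1-one | C[C@@](CC(=O)N1CCCC1)(O)CCO | intermediate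
3 | (3R)-3-methyl-1-(pyrrolidin-1-yl)-3,5-bis(triethylsilyloxy)pentan-1-one | C[C@@](CC(=O)N1CCCC1)(O[Si](CC)(CC)CC)CCO[Si](CC)(CC)CC | intermediate
4 | (3S)-3-methyl-3,5-bis(triethylsilyloxy)pentan-1-ol | C[C@@](CCO)(O[Si](CC)(CC)CC)CCO[Si](CC)(CC)CC | intermediate
5 | (3R)-1-(tert-butyldimethylsilyloxy)-3-methyl-3,5-bis(triethylsilyloxy)pentane | C[C@@](CCO[Si](C)(C)C(C)(C)C)(O[Si](CC)(CC)CC)CCO[Si](CC)(CC)CC | intermediate
6 | (3S)-5-(tert-butyldimethylsilyloxy)-3-methyl-3-(triethylsilyloxy)pentanal | C[C@@](CCO[Si](C)(C)C(C)(C)C)(O[Si](CC)(CC)CC)CC=O | intermediate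
7 | benzyl (triphenylphosphoranylidene)acetate | O=C(C=P(c1ccccc1)(c1ccccc1)c1ccccc1)OCc1ccccc1 | starting material
8 | benzyl (2E,5R)-7-(tert-butyldimethylsilyloxy)-5-methyl-5-(triethylsilyloxy)hept-2-enoate | C[C@@](CCO[Si](C)(C)C(C)(C)C)(O[Si](CC)(CC)CC)C/C=C/C(=O)OCc1ccccc1 | intermediate
9 | (5R)-7-(tert-butyldimethylsilyloxy)-5-methyl-5-(triethylsilyloxy)heptanoic acid | C[C@@](CCO[Si](C)(C)C(C)(C)C)(O[Si](CC)(CC)CC)CCCC(=O)O | intermediate
10 | (S)-4-benzyloxazolidin-2-one | O=C1OC[C@H](Cc2ccccc2)N1 | starting material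
11 | mixed pivalic anhydride of 9 | C[C@@](CCO[Si](C)(C)C(C)(C)C)(O[Si](CC)(CC)CC)CCCC(=O)OC(=O)C(C)(C)C | intermediate
12 | (S)-4-benzyl-3-[(5R)-7-(tert-butyldimethylsilyloxy)-5-methyl-5-(triethylsilyloxy)heptanoyl]oxazolidin-2-one | C[C@@](CCO[Si](C)(C)C(C)(C)C)(O[Si](CC)(CC)CC)CCCC(=O)N1[C@@H](Cc2ccccc2)COC1=O | intermediate
13 | methyl 2-[bis(2,2,2-trifluoroethoxy)phosphoryl]acetate | COC(=O)CP(=O)(OCC(F)(F)F)OCC(F)(F)F | starting material
14 | 1-chloro-2-iodoethane | ClCCI | starting material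
15 | methyl 2-[bis(2,2,2-trifluoroethoxy)phosphoryl]-4-chlorobutanoate (racemic) | COC(=O)C(CCCl)P(=O)(OCC(F)(F)F)OCC(F)(F)F | intermediate
16 | pent-4-enal | C=CCCC=O | starting material
17 | methyl (2Z)-2-(2-chloroethyl)hepta-2,6-dienoate | C=CCC/C=C(\C(=O)OC)CCCl | intermediate
18 | methyl (2Z)-2-(2-chloroethyl)-6,7-dihydroxyhept-2-enoate | OCC(O)CC/C=C(\C(=O)OC)CCCl | intermediate
19 | methyl (2Z)-2-(2-chloroethyl)-6-oxohex-2-enoate | O=CCC/C=C(\C(=O)OC)CCCl | intermediate
20 | (Z)-dibutylboron enolate of 12 | C[C@@](CCO[Si](C)(C)C(C)(C)C)(O[Si](CC)(CC)CC)CC/C=C(\OB(CCCC)CCCC)N1[C@@H](Cc2ccccc2)COC1=O | intermediate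
21 | (S)-4-benzyl-3-[(2S,3R,6Z)-9-chloro-3-hydroxy-7-(methoxycarbonyl)-2-{(3R)-5-(tert-butyldimethylsilyloxy)-3-methyl-3-(triethylsilyloxy)pentyl}non-6-enoyl]oxazolidin-2-one | C[C@@](CCO[Si](C)(C)C(C)(C)C)(O[Si](CC)(CC)CC)CC[C@@H]([C@H](O)CC/C=C(\C(=O)OC)CCCl)C(=O)N1[C@@H](Cc2ccccc2)COC1=O | intermediate
22 | methyl (2Z,6R,7S)-2-(2-chloroethyl)-6-hydroxy-8-[methoxy(methyl)amino]-8-oxo-7-[(3R)-5-(tert-butyldimethylsilyloxy)-3-methyl-3-(triethylsilyloxy)pentyl]oct-2-enoate | C[C@@](CCO[Si](C)(C)C(C)(C)C)(O[Si](CC)(CC)CC)CC[C@@H]([C@H](O)CC/C=C(\C(=O)OC)CCCl)C(=O)N(C)OC | intermediate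
23 | 6-O-tert-butyldimethylsilyl ether of 22 | C[C@@](CCO[Si](C)(C)C(C)(C)C)(O[Si](CC)(CC)CC)CC[C@@H]([C@H](O[Si](C)(C)C(C)(C)C)CC/C=C(\C(=O)OC)CCCl)C(=O)N(C)OC | intermediate
24 | methyl phenyl sulfone | CS(=O)(=O)c1ccccc1 | starting material
25 | methyl (2Z,6R,7S)-6-(tert-butyldimethylsilyloxy)-2-(2-chloroethyl)-8-oxo-9-(phenylsulfonyl)-7-[(3R)-5-(tert-butyldimethylsilyloxy)-3-methyl-3-(triethylsilyloxy)pentyl]non-2-enoate | C[C@@](CCO[Si](C)(C)C(C)(C)C)(O[Si](CC)(CC)CC)CC[C@@H]([C@H](O[Si](C)(C)C(C)(C)C)CC/C=C(\C(=O)OC)CCCl)C(=O)CS(=O)(=O)c1ccccc1 | intermediate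
26 | 2-(2-iodoethyl) analogue of 25 | C[C@@](CCO[Si](C)(C)C(C)(C)C)(O[Si](CC)(CC)CC)CC[C@@H]([C@H](O[Si](C)(C)C(C)(C)C)CC/C=C(\C(=O)OC)CCI)C(=O)CS(=O)(=O)c1ccccc1 | intermediate
27 | methyl (1Z,5R,6S)-5-(tert-butyldimethylsilyloxy)-7-oxo-8-(phenylsulfonyl)-6-[(3R)-5-(tert-butyldimethylsilyloxy)-3-methyl-3-(triethylsilyloxy)pentyl]cyclodec-1-ene-1-carboxylate | [C@@H]1(CC[C@@](C)(O[Si](CC)(CC)CC)CCO[Si](C)(C)C(C)(C)C)C(=O)C(S(=O)(=O)c2ccccc2)CC/C(C(=O)OC)=C/CC[C@H]1O[Si](C)(C)C(C)(C)C | intermediate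
28 | methyl (1Z,5R,6S)-5-(tert-butyldimethylsilyloxy)-7-oxo-6-[(3R)-5-(tert-butyldimethylsilyloxy)-3-methyl-3-(triethylsilyloxy)pentyl]cyclodec-1-ene-1-carboxylate | [C@@H]1(CC[C@@](C)(O[Si](CC)(CC)CC)CCO[Si](C)(C)C(C)(C)C)C(=O)CCC/C(C(=O)OC)=C/CC[C@H]1O[Si](C)(C)C(C)(C)C | intermediate
29 | methyl (1Z,5R,6R)-5-(tert-butyldimethylsilyloxy)-7-methylidene-6-[(3R)-5-(tert-butyldimethylsilyloxy)-3-methyl-3-(triethylsilyloxy)pentyl]cyclodec-1-ene-1-carboxylate (key-step precursor) | [C@@H]1(CC[C@@](C)(O[Si](CC)(CC)CC)CCO[Si](C)(C)C(C)(C)C)C(=C)CCC/C(C(=O)OC)=C/CC[C@H]1O[Si](C)(C)C(C)(C)C | intermediate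
30 | methyl (13R)-8α,15-bis(tert-butyldimethylsilyloxy)-13-(triethylsilyloxy)-17,18-dinorlabdan-19-oate (key-step product, C4 epimers) | [C@@H]1(O[Si](C)(C)C(C)(C)C)CC[C@@H]2[C@](C)(CCCC2C(=O)OC)[C@H]1CC[C@@](C)(O[Si](CC)(CC)CC)CCO[Si](C)(C)C(C)(C)C | intermediate
31 | lithium enolate of 30 | [C@@H]1(O[Si](C)(C)C(C)(C)C)CC[C@@H]2[C@](C)(CCCC2=C(O[Li])OC)[C@H]1CC[C@@](C)(O[Si](CC)(CC)CC)CCO[Si](C)(C)C(C)(C)C | intermediate
32 | methyl (13R)-8α,15-bis(tert-butyldimethylsilyloxy)-13-(triethylsilyloxy)-17-norlabdan-19-oate | [C@@H]1(O[Si](C)(C)C(C)(C)C)CC[C@@H]2[C@](C)(CCC[C@]2(C)C(=O)OC)[C@H]1CC[C@@](C)(O[Si](CC)(CC)CC)CCO[Si](C)(C)C(C)(C)C | intermediate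
33 | methyl (13R)-8α,13,15-trihydroxy-17-norlabdan-19-oate | [C@@H]1(O)CC[C@@H]2[C@](C)(CCC[C@]2(C)C(=O)OC)[C@H]1CC[C@@](C)(O)CCO | intermediate
34 | methyl (13R)-13-hydroxy-8,15-dioxo-17-norlabdan-19-oate | O=C1CC[C@@H]2[C@](C)(CCC[C@]2(C)C(=O)OC)[C@H]1CC[C@@](C)(O)CC=O | intermediate
35 | (13R)-13-hydroxy-19-methoxy-8,19-dioxo-17-norlabdan-15-oic acid | O=C1CC[C@@H]2[C@](C)(CCC[C@]2(C)C(=O)OC)[C@H]1CC[C@@](C)(O)CC(=O)O | intermediate
36 | (13R)-13-hydroxy-19-methoxy-19-oxolabd-8(17)-en-15-oic acid | C=C1CC[C@@H]2[C@](C)(CCC[C@]2(C)C(=O)OC)[C@H]1CC[C@@](C)(O)CC(=O)O | intermediate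
37 | (4S,5R,9S,10R,13R)-13-hydroxylabd-8(17)-ene-15,19-dioic acid | C=C1CC[C@@H]2[C@](C)(CCC[C@]2(C)C(=O)O)[C@H]1CC[C@@](C)(O)CC(=O)O | target

Total step count: 24. Longest linear sequence: 21 steps (steps 1–8, then 12–24); steps 9–11 form the convergent branch.

Steps most likely to fail

Step 19. The C10 radical may be reduced, or may take the allylic hydrogen from C6 by 1,5-transfer, faster than it closes the ring; the alkene may isomerise; or the ring may not fold chair–chair, which would spoil the ring fusion or the C9/C10 relationship. The fallback gives up the macrocycle and forms the same two rings by known reactions: a 6-exo hydrogen atom transfer Giese cyclisation for ring B and an ester enolate alkylation for ring A. It sets out from 12 and 16 and returns at 30. Cross-metathesis of 16 with methyl acrylate (second-generation Grubbs catalyst, (H2IMes)(PCy3)Cl2Ru=CHPh) would give methyl (2E)-6-oxohex-2-enoate F1. The syn-aldol of 12 with F1 under the conditions of step 12 would give the adduct F2, transamination as in step 13 the Weinreb amide F3, and silylation as in step 14 its TBS ether F4. ClCH2CH2CH2MgBr at −78 °C would convert F4 into the 3-chloropropyl ketone F5, and Zn/CH2Br2/TiCl4 would give the C10-methylene compound F6. Fe(acac)3 and PhSiH3 should then close ring B to the cyclohexane F7 through a chair in which the C8 oxygen, the C9 side chain and the C1–C3 chain are equatorial. LiN(iPr)2 would finally close ring A by 6-exo-tet alkylation of the C4 ester enolate with the C3 chloride, giving 30.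

Step 16. Closure of a ten-membered ring is slow, so intermolecular alkylation, O-alkylation or conjugate addition of the carbanion to the enoate may overtake it. The fallback closes the same C1–C2 bond by ring-closing metathesis to an enone and then reduces it. It sets out from 13 and 12 and returns at 28. Alkylation of 13 with allyl bromide (NaH) would give methyl 2-[bis(2,2,2-trifluoroethoxy)phosphoryl]pent-4-enoate F8. Still–Gennari olefination of F8 with 4-(tert-butyldimethylsilyloxy)butanal would give the (Z)-enoate silyl ether F9, Bu4NF the alcohol F10, and Dess–Martin periodinane the aldehyde F11. The syn-aldol of 12 with F11 would give the adduct F12, transamination the Weinreb amide F13, and silylation its TBS ether F14. CH2=CHMgBr would convert F14 into the vinyl ketone F15. Ring-closing metathesis (second-generation Grubbs catalyst, toluene, 80 °C, high dilution) between the vinyl ketone and the allyl group should give the macrocyclic dienone F16, and conjugate reduction of its C1=C2 enone with [(Ph3P)CuH]6 should give 28.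

Step 15. Chemoselectivity may be lost: the sulfonyl carbanion may add to the conjugated ester (1,2 or 1,4) or displace the chloride. The fallback makes the ketone by aldehyde addition and oxidation instead of acyl substitution. It sets out from 21 and returns at 25. Silylation of 21 (t-BuMe2SiOTf, 2,6-lutidine) would give the silylated imide F17, LiBH4 (THF/MeOH, 0 °C) the C10 primary alcohol F18, and Dess–Martin periodinane the aldehyde F19. (Phenylsulfonyl)methyllithium adds to an aldehyde at −78 °C far faster than to any ester and should give the β-hydroxy sulfone F20; Dess–Martin oxidation would then give 25.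

Further compounds

F1 | step 19 | methyl (2E)-6-oxohex-2-enoate | O=CCC/C=C/C(=O)OC
F2 | step 19 | (S)-4-benzyl-3-[(2S,3R,6E)-3-hydroxy-8-methoxy-8-oxo-2-{(3R)-5-(tert-butyldimethylsilyloxy)-3-methyl-3-(triethylsilyloxy)pentyl}oct-6-enoyl]oxazolidin-2-one | C[C@@](CCO[Si](C)(C)C(C)(C)C)(O[Si](CC)(CC)CC)CC[C@@H]([C@H](O)CC/C=C/C(=O)OC)C(=O)N1[C@@H](Cc2ccccc2)COC1=O
F3 | step 19 | Weinreb amide from F2 | C[C@@](CCO[Si](C)(C)C(C)(C)C)(O[Si](CC)(CC)CC)CC[C@@H]([C@H](O)CC/C=C/C(=O)OC)C(=O)N(C)OC
F4 | step 19 | tert-butyldimethylsilyl ether of F3 | C[C@@](CCO[Si](C)(C)C(C)(C)C)(O[Si](CC)(CC)CC)CC[C@@H]([C@H](O[Si](C)(C)C(C)(C)C)CC/C=C/C(=O)OC)C(=O)N(C)OC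
F5 | step 19 | 3-chloropropyl ketone (C10 ketone carrying C1–C3 with chloride on C3) | C[C@@](CCO[Si](C)(C)C(C)(C)C)(O[Si](CC)(CC)CC)CC[C@@H]([C@H](O[Si](C)(C)C(C)(C)C)CC/C=C/C(=O)OC)C(=O)CCCCl
F6 | step 19 | C10-methylene compound from F5 | C[C@@](CCO[Si](C)(C)C(C)(C)C)(O[Si](CC)(CC)CC)CC[C@@H]([C@H](O[Si](C)(C)C(C)(C)C)CC/C=C/C(=O)OC)C(=C)CCCCl
F7 | step 19 | ring B cyclohexane: methyl [2-(3-chloropropyl)-2-methyl-4-(tert-butyldimethylsilyloxy)-3-{(3R)-5-(tert-butyldimethylsilyloxy)-3-methyl-3-(triethylsilyloxy)pentyl}cyclohexyl]acetate (5α-H, 8α-oxygen, 9β side chain, 10β-methyl) | [C@@H]1(O[Si](C)(C)C(C)(C)C)CC[C@@H](CC(=O)OC)[C@](C)(CCCCl)[C@H]1CC[C@@](C)(O[Si](CC)(CC)CC)CCO[Si](C)(C)C(C)(C)C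
F8 | step 16 | methyl 2-[bis(2,2,2-trifluoroethoxy)phosphoryl]pent-4-enoate | COC(=O)C(CC=C)P(=O)(OCC(F)(F)F)OCC(F)(F)F
F9 | step 16 | methyl (2Z)-6-(tert-butyldimethylsilyloxy)-2-(prop-2-en-1-yl)hex-2-enoate | C=CC/C(C(=O)OC)=C/CCCO[Si](C)(C)C(C)(C)C
F10 | step 16 | methyl (2Z)-6-hydroxy-2-(prop-2-en-1-yl)hex-2-enoate | C=CC/C(C(=O)OC)=C/CCCO
F11 | step 16 | methyl (2Z)-6-oxo-2-(prop-2-en-1-yl)hex-2-enoate | C=CC/C(C(=O)OC)=C/CCC=O
F12 | step 16 | syn-aldol adduct of 12 with F11 | C[C@@](CCO[Si](C)(C)C(C)(C)C)(O[Si](CC)(CC)CC)CC[C@@H]([C@H](O)CC/C=C(\C(=O)OC)CC=C)C(=O)N1[C@@H](Cc2ccccc2)COC1=O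
F13 | step 16 | Weinreb amide from F12 | C[C@@](CCO[Si](C)(C)C(C)(C)C)(O[Si](CC)(CC)CC)CC[C@@H]([C@H](O)CC/C=C(\C(=O)OC)CC=C)C(=O)N(C)OC
F14 | step 16 | tert-butyldimethylsilyl ether of F13 | C[C@@](CCO[Si](C)(C)C(C)(C)C)(O[Si](CC)(CC)CC)CC[C@@H]([C@H](O[Si](C)(C)C(C)(C)C)CC/C=C(\C(=O)OC)CC=C)C(=O)N(C)OC
F15 | step 16 | vinyl ketone from F14 | C[C@@](CCO[Si](C)(C)C(C)(C)C)(O[Si](CC)(CC)CC)CC[C@@H]([C@H](O[Si](C)(C)C(C)(C)C)CC/C=C(\C(=O)OC)CC=C)C(=O)C=C
F16 | step 16 | macrocyclic dienone (C1=C2 enone, C10 ketone, C4=C5 (Z)-enoate) | [C@@H]1(CC[C@@](C)(O[Si](CC)(CC)CC)CCO[Si](C)(C)C(C)(C)C)C(=O)C=CC/C(C(=O)OC)=C/CC[C@H]1O[Si](C)(C)C(C)(C)C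
F17 | step 15 | 3-O-tert-butyldimethylsilyl ether of 21 | C[C@@](CCO[Si](C)(C)C(C)(C)C)(O[Si](CC)(CC)CC)CC[C@@H]([C@H](O[Si](C)(C)C(C)(C)C)CC/C=C(\C(=O)OC)CCCl)C(=O)N1[C@@H](Cc2ccccc2)COC1=O
F18 | step 15 | C10 primary alcohol from F17 | C[C@@](CCO[Si](C)(C)C(C)(C)C)(O[Si](CC)(CC)CC)CC[C@@H]([C@H](O[Si](C)(C)C(C)(C)C)CC/C=C(\C(=O)OC)CCCl)CO
F19 | step 15 | C10 aldehyde from F18 | C[C@@](CCO[Si](C)(C)C(C)(C)C)(O[Si](CC)(CC)CC)CC[C@@H]([C@H](O[Si](C)(C)C(C)(C)C)CC/C=C(\C(=O)OC)CCCl)C=O
F20 | step 15 | β-hydroxy sulfone from F19 (C10 epimers) | C[C@@](CCO[Si](C)(C)C(C)(C)C)(O[Si](CC)(CC)CC)CC[C@@H]([C@H](O[Si](C)(C)C(C)(C)C)CC/C=C(\C(=O)OC)CCCl)C(O)CS(=O)(=O)c1ccccc1
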